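**Retrosynthetic overview**

Locants are those of cyclohepta[b]furan-2-one: O1, C2 (C=O), C3, C3a, C4–C8, C8a; side chain C1′–C3′ on C6. Ring A is the lactone, ring B the carbocycle.

1. In ring B the pair C5 (C–CH3, sp2) / C6 (CH–side chain) is a two-carbon unit. It is framed by the five-carbon arc C4–C3a–C8a–C8–C7, which carries all of ring A. Removing the C7 methyl (retro-conjugate addition) and oxidising C1′ leaves a 6-acyl-cyclohepta-4,6-diene, i.e. an alkyne inserted into the C=C of a cyclopentene.
2. Key disconnection: C4=C5 and C6=C7 together, by tandem ring-opening / enyne / ring-closing metathesis of the commercial enantiopure cis-fused cyclopentene lactone 5 with internal alkyne 4. Lactone 5 supplies ring A and both fusion stereocentres; alkyne 4 supplies C5, C6, the C5 methyl and the side chain.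
3. After oxidation at C1′, Me2CuLi adds to C7 from the convex face, C6 is equilibrated to trans, and a catalyst-controlled reduction sets C1′.
4. End game: α-methylenation of the lactone, desilylation, selective primary acetylation, angeloylation.
5. Ring order: ring A is present from the start; ring B is formed in step 2 by two-carbon ring expansion of the cyclopentene (five to seven).

Key step: step 2

Remark: C1′ of alkyne 4 is used racemic, because it becomes a ketone in step 4 and is set again in step 6.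

**Route**

Step 1
Reactants: 1 3-[(tert-butyldimethylsilyl)oxy]propanal; 2 prop-1-yn-1-ylmagnesium bromide (CH3C≡CMgBr)
Product: 4 rac-1-[(tert-butyldimethylsilyl)oxy]hex-4-yn-3-yl acetate, via bromomagnesium alkoxide 3 (not isolated)
Conditions: THF, −78 °C to 0 °C; then Ac2O, 0 °C to rt
Reagents that add atoms: acetic anhydride, CC(=O)OC(C)=O
Why: Grignard addition of the alkynyl reagent to the aldehyde followed by acylation of the magnesium alkoxide in the same flask; the new carbinol centre is racemic, which does not matter because it is oxidised in step 4.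

Step 2
Reactants: 4 rac-1-[(tert-butyldimethylsilyl)oxy]hex-4-yn-3-yl acetate; 5 (1R,5S)-2-oxabicyclo[3.3.0]oct-6-en-3-one
Product: 6 (3aS,8aR)-6-{1-acetoxy-3-[(tert-butyldimethylsilyl)oxy]propyl}-5-methyl-3,3a,8,8a-tetrahydro-2H-cyclohepta[b]furan-2-one (both C1′ epimers)
Conditions: second-generation Grubbs catalyst RuCl2(=CHPh)(PCy3)(H2IMes) (10 mol%), CH2Cl2 (0.02 M), 40 °C, slow addition of 4 (2 equiv)
Reagents that add atoms: none
Why: Proposed new method: a ruthenium alkylidene opens the cyclopentene C=C of 5, the resulting alkylidene inserts the alkyne of 4 to give a vinylcarbene, and ring-closing metathesis onto the other former alkene carbon releases the propagating carbene, so the alkyne is formally inserted into the C=C bond; the closest known reaction is the tandem ring-opening/enyne/ring-closing metathesis of cyclopentene with terminal alkynes to 2-substituted cyclohepta-1,3-dienes, together with cross enyne metathesis of internal propargylic esters, extended here to an internal alkyne and a fused, unsymmetrical cyclopentene. Ring B is closed as a seven-membered 1,3-diene by ring-closing metathesis of the vinylcarbene onto the tethered alkene (new C4=C5 and C6=C7, both endocyclic and necessarily cis), while ring A is carried through unchanged. No stereocentre is created: C3a and C8a come from 5 and are not touched, and C1′ is racemic and is erased in step 4. The step needs regioselectivity in pairing the two alkyne carbons with the two alkene carbons. Sterics should secure it: the alkene carbon next to the ring-fusion methine (future C4) is hindered and the one next to CH2 (future C7) is open, and the alkyne carbons differ as CH3-bearing versus branched acetoxyalkyl-bearing, so carbene C–C bond formation at the open alkene carbon and ruthenium placement on the more substituted alkyne carbon both lead to C4=C5 / C6=C7. Slow addition of the alkyne suppresses alkyne oligomerisation, and the low ring strain of 5 at this dilution disfavours ring-opening polymerisation.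

Step 3
Reactants: 6 (3aS,8aR)-6-{1-acetoxy-3-[(tert-butyldimethylsilyl)oxy]propyl}-5-methyl-3,3a,8,8a-tetrahydro-2H-cyclohepta[b]furan-2-one
Product: 7 (3aS,8aR)-6-{3-[(tert-butyldimethylsilyl)oxy]-1-hydroxypropyl}-5-methyl-3,3a,8,8a-tetrahydro-2H-cyclohepta[b]furan-2-one (both C1′ epimers)
Conditions: K2CO3 (0.2 equiv), MeOH, 0 °C
Reagents that add atoms: none
Why: Carbonate-catalysed transesterification removes the allylic acetate, while the primary silyl ether survives and the γ-lactone, if opened, should reclose on neutralisation; no stereocentre is affected.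

Step 4
Reactants: 7 (3aS,8aR)-6-{3-[(tert-butyldimethylsilyl)oxy]-1-hydroxypropyl}-5-methyl-3,3a,8,8a-tetrahydro-2H-cyclohepta[b]furan-2-one
Product: 8 (3aS,8aR)-6-{3-[(tert-butyldimethylsilyl)oxy]propanoyl}-5-methyl-3,3a,8,8a-tetrahydro-2H-cyclohepta[b]furan-2-one
Conditions: Dess–Martin periodinane, CH2Cl2, 0 °C to rt
Reagents that add atoms: none
Why: Dess–Martin oxidation of the secondary dienylic alcohol should give the cross-conjugated 2-acyl-1,3-diene under neutral conditions, which avoids base-induced vinylogous elimination of the C8a lactone oxygen; both C1′ epimers converge on one ketone.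

Step 5
Reactants: 8 (3aS,8aR)-6-{3-[(tert-butyldimethylsilyl)oxy]propanoyl}-5-methyl-3,3a,8,8a-tetrahydro-2H-cyclohepta[b]furan-2-one
Product: 11 (3aS,6S,7R,8aR)-6-{3-[(tert-butyldimethylsilyl)oxy]propanoyl}-5,7-dimethyl-3,3a,6,7,8,8a-hexahydro-2H-cyclohepta[b]furan-2-one, via lithium dienolate 9 (not isolated), via cis ketone 10 (not isolated)
Conditions: Me2CuLi (from MeLi and CuI), Et2O, −78 °C; AcOH, −78 °C; then DBU (0.1 equiv), CH2Cl2, 0 °C
Reagents that add atoms: lithium dimethylcuprate, [Li+].C[Cu-]C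
Why: Gilman cuprate 1,4-addition should place the methyl on C7, the β-carbon of the enone, from the convex face opposite ring A, and kinetic α-protonation of the dienolate keeps the C4=C5 alkene out of conjugation; DBU equilibration through the same dienolate (α-protonation being faster than γ-protonation) should then convert the 6,7-cis ketone into the more stable 6,7-trans ketone.

Step 6
Reactants: 11 (3aS,6S,7R,8aR)-6-{3-[(tert-butyldimethylsilyl)oxy]propanoyl}-5,7-dimethyl-3,3a,6,7,8,8a-hexahydro-2H-cyclohepta[b]furan-2-one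
Product: 13 (3aS,6S,7R,8aR)-6-{(1S)-3-[(tert-butyldimethylsilyl)oxy]-1-hydroxypropyl}-5,7-dimethyl-3,3a,6,7,8,8a-hexahydro-2H-cyclohepta[b]furan-2-one, via catechol borate ester 12 (not isolated)
Conditions: (R)-2-methyl-CBS-oxazaborolidine (0.2 equiv), catecholborane, toluene, −78 °C; aqueous work-up
Reagents that add atoms: none
Why: Corey–Bakshi–Shibata reduction, in which the (R)-oxazaborolidine distinguishes the branched ring carbon C6 (large) from the CH2CH2OSi arm (small) and should deliver hydride to give the (1′S)-carbinol under catalyst control, with catecholborane sparing the alkene and the lactone.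

Step 7
Reactants: 13 (3aS,6S,7R,8aR)-6-{(1S)-3-[(tert-butyldimethylsilyl)oxy]-1-hydroxypropyl}-5,7-dimethyl-3,3a,6,7,8,8a-hexahydro-2H-cyclohepta[b]furan-2-one
Product: 14 (3aS,6S,7R,8aR)-6-{(1S)-1,3-bis[(tert-butyldimethylsilyl)oxy]propyl}-5,7-dimethyl-3,3a,6,7,8,8a-hexahydro-2H-cyclohepta[b]furan-2-one
Conditions: TBSOTf, 2,6-lutidine, CH2Cl2, −78 °C to 0 °C
Reagents that add atoms: tert-butyldimethylsilyl triflate, CC(C)(C)[Si](C)(C)OS(=O)(=O)C(F)(F)F
Why: Silylation of the hindered secondary alcohol with the silyl triflate protects it against the strong base of step 8; no stereocentre is touched.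

Step 8
Reactants: 14 (3aS,6S,7R,8aR)-6-{(1S)-1,3-bis[(tert-butyldimethylsilyl)oxy]propyl}-5,7-dimethyl-3,3a,6,7,8,8a-hexahydro-2H-cyclohepta[b]furan-2-one
Product: 16 3-[(dimethylamino)methyl] derivative of 14 (C3 epimers), via lactone lithium enolate 15 (not isolated)
Conditions: LiN(iPr)2 (LDA), THF, −78 °C; then CH2=NMe2+ I−, −78 °C to rt
Reagents that add atoms: N,N-dimethylmethyleneiminium iodide (Eschenmoser's salt), C=[N+](C)C.[I-]
Why: Kinetic enolisation of the lactone at C3, the only acidic C–H left, and Mannich reaction with the iminium salt; the configuration at C3 is irrelevant because C3 becomes sp2 in step 9.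

Step 9
Reactants: 16 3-[(dimethylamino)methyl] derivative of 14
Product: 18 (3aR,6S,7R,8aR)-6-{(1S)-1,3-bis[(tert-butyldimethylsilyl)oxy]propyl}-5,7-dimethyl-3-methylidene-3,3a,6,7,8,8a-hexahydro-2H-cyclohepta[b]furan-2-one, via trimethylammonium iodide 17 (not isolated)
Conditions: MeI, THF/MeOH, rt; then aq. NaHCO3, CH2Cl2, rt
Reagents that add atoms: none
Why: Quaternisation of the amine and base-induced β-elimination of trimethylamine (E1cB) should unveil the α-methylene lactone.

Step 10
Reactants: 18 (3aR,6S,7R,8aR)-6-{(1S)-1,3-bis[(tert-butyldimethylsilyl)oxy]propyl}-5,7-dimethyl-3-methylidene-3,3a,6,7,8,8a-hexahydro-2H-cyclohepta[b]furan-2-one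
Product: 19 (3aR,6S,7R,8aR)-6-[(1S)-1,3-dihydroxypropyl]-5,7-dimethyl-3-methylidene-3,3a,6,7,8,8a-hexahydro-2H-cyclohepta[b]furan-2-one
Conditions: HF·pyridine, pyridine/THF, 0 °C to rt
Reagents that add atoms: none
Why: Fluoride cleavage of both silyl ethers under buffered, non-nucleophilic conditions that the Michael-accepting α-methylene lactone should tolerate.

Step 11
Reactants: 19 (3aR,6S,7R,8aR)-6-[(1S)-1,3-dihydroxypropyl]-5,7-dimethyl-3-methylidene-3,3a,6,7,8,8a-hexahydro-2H-cyclohepta[b]furan-2-one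
Product: 20 (3S)-3-hydroxy-3-[(3aR,6S,7R,8aR)-5,7-dimethyl-3-methylidene-2-oxo-3,3a,6,7,8,8a-hexahydro-2H-cyclohepta[b]furan-6-yl]propyl acetate
Conditions: AcCl (1.05 equiv), 2,4,6-collidine, CH2Cl2, −78 °C
Reagents that add atoms: acetyl chloride, CC(=O)Cl
Why: Chemoselective acylation of the primary hydroxyl over the hindered secondary one at low temperature with a weak, hindered base.

Step 12
Reactants: 20 (3S)-3-hydroxy-3-[(3aR,6S,7R,8aR)-5,7-dimethyl-3-methylidene-2-oxo-3,3a,6,7,8,8a-hexahydro-2H-cyclohepta[b]furan-6-yl]propyl acetate; 21 angelic acid, (Z)-2-methylbut-2-enoic acid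
Product: 23 (1S)-3-acetoxy-1-[(3aR,6S,7R,8aR)-5,7-dimethyl-3-methylidene-2-oxo-3,3a,6,7,8,8a-hexahydro-2H-cyclohepta[b]furan-6-yl]propyl (Z)-2-methylbut-2-enoate (CNP0163960.1), via mixed anhydride 22 (not isolated)
Conditions: 21, 2,4,6-trichlorobenzoyl chloride, Et3N, toluene, rt; then 20, 80 °C
Reagents that add atoms: none
Why: Yamaguchi esterification, in which the mixed anhydride acylates the secondary alcohol without a nucleophilic catalyst, conditions under which the (Z)-2-methylbut-2-enoyl group should not isomerise to the (E)-isomer; C1′ keeps its configuration because its C–O bond is not broken.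

**Compound list**

1 | 3-[(tert-butyldimethylsilyl)oxy]propanal | O=CCCO[Si](C)(C)C(C)(C)C | starting material
2 | prop-1-yn-1-ylmagnesium bromide | CC#C[Mg]Br | starting material
3 | bromomagnesium 1-[(tert-butyldimethylsilyl)oxy]hex-4-yn-3-olate (racemic) | CC#CC(CCO[Si](C)(C)C(C)(C)C)O[Mg]Br | intermediate
4 | rac-1-[(tert-butyldimethylsilyl)oxy]hex-4-yn-3-yl acetate | CC#CC(CCO[Si](C)(C)C(C)(C)C)OC(C)=O | intermediate
5 | (1R,5S)-2-oxabicyclo[3.3.0]oct-6-en-3-one, i.e. (3aS,6aR)-3,3a,6,6a-tetrahydro-2H-cyclopenta[b]furan-2-one, cis-fused | O=C1O[C@@H]2CC=C[C@@H]2C1 | starting material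
6 | (3aS,8aR)-6-{1-acetoxy-3-[(tert-butyldimethylsilyl)oxy]propyl}-5-methyl-3,3a,8,8a-tetrahydro-2H-cyclohepta[b]furan-2-one (both C1′ epimers) | C1C(=O)O[C@@H]2CC=C(C(CCO[Si](C)(C)C(C)(C)C)OC(C)=O)C(C)=C[C@H]12 | intermediate
7 | (3aS,8aR)-6-{3-[(tert-butyldimethylsilyl)oxy]-1-hydroxypropyl}-5-methyl-3,3a,8,8a-tetrahydro-2H-cyclohepta[b]furan-2-one (both C1′ epimers) | C1C(=O)O[C@@H]2CC=C(C(O)CCO[Si](C)(C)C(C)(C)C)C(C)=C[C@H]12 | intermediate
8 | (3aS,8aR)-6-{3-[(tert-butyldimethylsilyl)oxy]propanoyl}-5-methyl-3,3a,8,8a-tetrahydro-2H-cyclohepta[b]furan-2-one | C1C(=O)O[C@@H]2CC=C(C(=O)CCO[Si](C)(C)C(C)(C)C)C(C)=C[C@H]12 | intermediate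
9 | lithium dienolate (C6=C1′) formed by methyl addition to C7 of 8, (7R) | C1C(=O)O[C@@H]2C[C@@H](C)C(=C([O-])CCO[Si](C)(C)C(C)(C)C)C(C)=C[C@H]12.[Li+] | intermediate
10 | (3aS,6R,7R,8aR)-6-{3-[(tert-butyldimethylsilyl)oxy]propanoyl}-5,7-dimethyl-3,3a,6,7,8,8a-hexahydro-2H-cyclohepta[b]furan-2-one (6,7-cis) | C1C(=O)O[C@@H]2C[C@@H](C)[C@@H](C(=O)CCO[Si](C)(C)C(C)(C)C)C(C)=C[C@H]12 | intermediate
11 | (3aS,6S,7R,8aR)-6-{3-[(tert-butyldimethylsilyl)oxy]propanoyl}-5,7-dimethyl-3,3a,6,7,8,8a-hexahydro-2H-cyclohepta[b]furan-2-one (6,7-trans) | C1C(=O)O[C@@H]2C[C@@H](C)[C@H](C(=O)CCO[Si](C)(C)C(C)(C)C)C(C)=C[C@H]12 | intermediate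
12 | catechol borate ester of alcohol 13 (1′S) | C1C(=O)O[C@@H]2C[C@@H](C)[C@H]([C@H](CCO[Si](C)(C)C(C)(C)C)OB3Oc4ccccc4O3)C(C)=C[C@H]12 | intermediate
13 | (3aS,6S,7R,8aR)-6-{(1S)-3-[(tert-butyldimethylsilyl)oxy]-1-hydroxypropyl}-5,7-dimethyl-3,3a,6,7,8,8a-hexahydro-2H-cyclohepta[b]furan-2-one | C1C(=O)O[C@@H]2C[C@@H](C)[C@H]([C@H](CCO[Si](C)(C)C(C)(C)C)O)C(C)=C[C@H]12 | intermediate
14 | (3aS,6S,7R,8aR)-6-{(1S)-1,3-bis[(tert-butyldimethylsilyl)oxy]propyl}-5,7-dimethyl-3,3a,6,7,8,8a-hexahydro-2H-cyclohepta[b]furan-2-one | C1C(=O)O[C@@H]2C[C@@H](C)[C@H]([C@H](CCO[Si](C)(C)C(C)(C)C)O[Si](C)(C)C(C)(C)C)C(C)=C[C@H]12 | intermediate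
15 | lithium enolate (C2=C3) of lactone 14 | C1=C([O-])O[C@@H]2C[C@@H](C)[C@H]([C@H](CCO[Si](C)(C)C(C)(C)C)O[Si](C)(C)C(C)(C)C)C(C)=C[C@H]12.[Li+] | intermediate
16 | 3-[(dimethylamino)methyl] derivative of 14 (C3 epimers) | CN(C)CC1C(=O)O[C@@H]2C[C@@H](C)[C@H]([C@H](CCO[Si](C)(C)C(C)(C)C)O[Si](C)(C)C(C)(C)C)C(C)=C[C@H]12 | intermediate
17 | trimethylammonium iodide from 16 | C[N+](C)(C)CC1C(=O)O[C@@H]2C[C@@H](C)[C@H]([C@H](CCO[Si](C)(C)C(C)(C)C)O[Si](C)(C)C(C)(C)C)C(C)=C[C@H]12.[I-] | intermediate
18 | (3aR,6S,7R,8aR)-6-{(1S)-1,3-bis[(tert-butyldimethylsilyl)oxy]propyl}-5,7-dimethyl-3-methylidene-3,3a,6,7,8,8a-hexahydro-2H-cyclohepta[b]furan-2-one | C=C1C(=O)O[C@@H]2C[C@@H](C)[C@H]([C@H](CCO[Si](C)(C)C(C)(C)C)O[Si](C)(C)C(C)(C)C)C(C)=C[C@H]12 | intermediate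
19 | (3aR,6S,7R,8aR)-6-[(1S)-1,3-dihydroxypropyl]-5,7-dimethyl-3-methylidene-3,3a,6,7,8,8a-hexahydro-2H-cyclohepta[b]furan-2-one | C=C1C(=O)O[C@@H]2C[C@@H](C)[C@H]([C@H](CCO)O)C(C)=C[C@H]12 | intermediate
20 | (3S)-3-hydroxy-3-[(3aR,6S,7R,8aR)-5,7-dimethyl-3-methylidene-2-oxo-3,3a,6,7,8,8a-hexahydro-2H-cyclohepta[b]furan-6-yl]propyl acetate | C=C1C(=O)O[C@@H]2C[C@@H](C)[C@H]([C@H](CCOC(C)=O)O)C(C)=C[C@H]12 | intermediate
21 | angelic acid, (Z)-2-methylbut-2-enoic acid | OC(=O)/C(C)=C\C | starting material
22 | (Z)-2-methylbut-2-enoic 2,4,6-trichlorobenzoic anhydride | O=C(OC(=O)/C(C)=C\C)c1c(Cl)cc(Cl)cc1Cl | intermediate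
23 | (1S)-3-acetoxy-1-[(3aR,6S,7R,8aR)-5,7-dimethyl-3-methylidene-2-oxo-3,3a,6,7,8,8a-hexahydro-2H-cyclohepta[b]furan-6-yl]propyl (Z)-2-methylbut-2-enoate | C=C1C(=O)O[C@@H]2C[C@@H](C)[C@H]([C@H](CCOC(C)=O)OC(=O)/C(C)=C\C)C(C)=C[C@H]12 | target

**Step count and risks**

Total step count: 12. Longest linear sequence: 12 steps (from aldehyde 1; 11 from lactone 5).

Steps most likely to fail:

1. Step 2 (proposed new method). What may go wrong: the ring-opened alkylidene may equilibrate between its two termini and erode the regiochemical pairing of alkyne and alkene carbons; ring opening of the low-strain fused cyclopentene may stall; the alkyne may oligomerise. Fallback, setting out from lactone 5 and aldehyde 1 and returning at dienone 8, forms the two bonds one after the other by known reactions. Ozonolysis of 5 (O3, CH2Cl2, −78 °C; PPh3) should give the cis dialdehyde F1. Aldehyde 1 with methallylmagnesium chloride, CH2=C(CH3)CH2MgCl, should give the homoallylic alcohol F2, and Dess–Martin oxidation the β,γ-unsaturated ketone F3. The lithium dienolate of F3 (LiN(iPr)2, THF, −78 °C, α-attack) is expected to add to the unhindered CH2CHO arm of F1 to give the β-hydroxy ketone F4. Dehydration with Burgess reagent should give the (E)-enone aldehyde F5, in which the ring CH2 and the isopropenyl group are cis. Takai–Lombardo methylenation (CH2Br2, Zn, TiCl4) of the remaining, hindered aldehyde should give the triene F6. Ring-closing metathesis of the vinyl and isopropenyl groups with the second-generation Grubbs catalyst then closes C4=C5 and delivers 8. The sequence is longer and F1 is base-sensitive, but each bond is formed at a defined terminus.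

2. Step 5. What may go wrong: insufficient facial selectivity of methyl delivery at C7; and, during equilibration at C6, γ-protonation of the dienolate, which would move the C4=C5 alkene into conjugation with the ketone. Fallback, setting out from dienone 8 and returning at ketone 11, replaces thermodynamic control by kinetic, reagent-controlled protonation. Me2CuLi with Me3SiCl (Et2O, −78 °C) should give the isolable trimethylsilyl dienol ether F7. F7 is then protonated at −78 °C in toluene with a Lewis acid-assisted chiral Brønsted acid (SnCl4 with a 1,1′-bi-2-naphthol monoalkyl ether, enantiomer chosen to deliver the proton to the face syn to the C7 methyl). This gives 11 without any enolate equilibration.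

3. Step 6. What may go wrong: the intrinsic (Felkin-type) bias of the α-branched ketone may oppose the catalyst, giving the C1′ epimer or a mixture. Fallback, setting out from ketone 11 and returning at alcohol 13, accepts the substrate-preferred epimer and inverts it. Reduction with LiBH(sBu)3 (L-Selectride), THF, −78 °C, is expected to give the (1′R)-alcohol F8. Mitsunobu reaction (4-nitrobenzoic acid, PPh3, diisopropyl azodicarboxylate, toluene, 0 °C) should give the inverted (1′S)-4-nitrobenzoate F9. Methanolysis (K2CO3, MeOH, 0 °C) then gives 13.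

**Further compounds**

F1 | step 2 | cis-2-(2-oxoethyl)-3-formyl-γ-butyrolactone (dialdehyde from 5) | O=C1O[C@H](CC=O)[C@H](C=O)C1
F2 | step 2 | 1-[(tert-butyldimethylsilyl)oxy]-5-methylhex-5-en-3-ol (racemic) | CC(=C)CC(O)CCO[Si](C)(C)C(C)(C)C
F3 | step 2 | 1-[(tert-butyldimethylsilyl)oxy]-5-methylhex-5-en-3-one | CC(=C)CC(=O)CCO[Si](C)(C)C(C)(C)C
F4 | step 2 | β-hydroxy ketone from aldol addition of F3 to the CH2CHO arm of F1 (new centres unassigned) | O=C1O[C@H](CC(O)C(C(C)=C)C(=O)CCO[Si](C)(C)C(C)(C)C)[C@H](C=O)C1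
F5 | step 2 | (E)-enone aldehyde from dehydration of F4 | O=C1O[C@H](C/C=C(\C(C)=C)C(=O)CCO[Si](C)(C)C(C)(C)C)[C@H](C=O)C1
F6 | step 2 | triene from methylenation of F5 | O=C1O[C@H](C/C=C(\C(C)=C)C(=O)CCO[Si](C)(C)C(C)(C)C)[C@H](C=C)C1
F7 | step 5 | trimethylsilyl dienol ether (C6=C1′) of ketone 11 | C1C(=O)O[C@@H]2C[C@@H](C)C(=C(O[Si](C)(C)C)CCO[Si](C)(C)C(C)(C)C)C(C)=C[C@H]12
F8 | step 6 | (1′R)-epimer of alcohol 13 | C1C(=O)O[C@@H]2C[C@@H](C)[C@H]([C@@H](CCO[Si](C)(C)C(C)(C)C)O)C(C)=C[C@H]12
F9 | step 6 | (1′S)-4-nitrobenzoate of alcohol 13 | C1C(=O)O[C@@H]2C[C@@H](C)[C@H]([C@H](CCO[Si](C)(C)C(C)(C)C)OC(=O)c3ccc(cc3)[N+](=O)[O-])C(C)=C[C@H]12
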